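The pitfall here is to carry the fraction lost per hour in the cedar run unchanged over to green and grey, whose charge is twice as large.

the same everywhere: gas 17 mM (held)

| run | left-handed substrate | right-handed substrate | remark | time |
|---|---|---|---|---|
| cedar | 0.025 M | 0.025 M | run made earlier |  |
| green | 0.050 M | 0.050 M |  | 50 h |
| grey | 0.050 M | 0.050 M |  | 15 h |

- cedar (time / h: right-handed substrate / %, left-handed substrate / %): 1.33: 49.4, 49.8; 2.00: 49.6, 49.5; 3.00: 49.4, 49.1; 5.00: 49.6, 47.5; 10.0: 46.5, 44.9; 15.0: 46.2, 40.1

(scatter of a reading: 0.5 percentage points)

1. the flask that ends with the higher excess of right-handed substrate over left-handed substrate among what is left of the two, or "neither" when 2 percentage points or less lies between them (green / grey / neither)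
2. excess of right-handed substrate over left-handed substrate among what is left of the two at the end, green
3. excess of right-handed substrate over left-handed substrate among what is left of the two at the end, grey

- partner is single-handed; left-handed substrate and right-handed substrate are mirror images of each other, charged as a racemate, each of them at the stated concentration
- at the start none of the gas is in solution
- an excess is the difference of the two amounts in percent of their sum
- an excess is below zero if the other one leads
- the handed part of partner does not stay in what it makes, so the products of the two hands are mirror images too

I take both hands to lose a fraction per hour proportional to the same partner level, so I follow one rate, the climb of the logarithm of right-handed over left-handed substrate. In the cedar run I count from 2.00 h, where I put the end of the lag while gas enters, to 15.0 h, where right-handed substrate stands at 46.2% and left-handed at 40.1%, which gives 0.0109 h⁻¹, and this handedness gain per hour is a reading that carries the scatter of the data.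

I assume that the supply of partner from the held gas is the rate-limiting step, so the amount lost per hour stays as it was, and as a fraction of the larger charge the gain falls by a factor of 2.00 to 0.00545 h⁻¹. With a steady gain the integral is a product: green has 48.0 h after the lag and reaches a logarithm of 0.261, and grey has 13.0 h and reaches 0.0708. The excess is the hyperbolic tangent of half that logarithm, so I expect 13.0% for green and 3.54% for grey, with green higher by more than the margin.

The forecast names green, with 21% for green and 6% for grey, on the assumption that “doubling the concentration leaves fractional conversion unchanged”, and there it differs from my reckoning.

The flask gives green, with 12.6% for green and 4.40% for grey.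

    partner + left-handed substrate → left-handed product (k = 5.80 M⁻¹ h⁻¹)
    partner + right-handed substrate → right-handed product (k = 1.90 M⁻¹ h⁻¹)
    left-handed substrate ⇌ right-handed substrate (k = 0.0140 h⁻¹)
    gas ⇌ partner, rate k4*(csat - [partner]) (kL = 0.0560 h⁻¹)
    2 partner → homo dimer (k = 3.40 M⁻¹ h⁻¹)
    partner → decomposed reagent (k = 0.0180 h⁻¹)

Turned back into a logarithm over the hours I counted after the lag, the excess of green is an average gain of 0.00528 h⁻¹, against the 0.00545 h⁻¹ I took from 0.0109 h⁻¹. The flask green read at 30 h instead has 28.0 h after the lag as I count it, so the reckoning gives a logarithm of 0.152 and an excess of 7.61%. That flask stands at 8.40%, with 73% of the charged left-handed substrate still there and 86% of the charged right-handed substrate.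

The numbers in the tables come from a simulation from invented constants, and the scatter is random.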